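**Retrosynthetic overview**
- The target is reached by hydrogenolysis of an octabenzyl precursor (both gallates as 3,4,5-tris(benzyloxy)benzoates, 7-OH and 3'-OH as benzyl ethers). The 3-OH comes from anti-selective hydroboration–oxidation of a (2S)-flav-3-ene.
- The C2–C1' bond is made by catalyst-controlled, enantioconvergent transfer of the complete B-ring aryl group (a diethyl arylboronate already carrying its gallate) to C2 of a racemic 2-ethoxy-2H-chromene that already carries the 5-O-gallate.
- Enabling feature: C2 lies between the ring oxygen O1 and a C3=C4 bond conjugated to the A ring. A C2 acetal therefore ionises to the achiral, aromatic chromenylium (1-benzopyrylium) cation, both acetal enantiomers give one C2 configuration, and the C3=C4 bond left behind is the handle for the trans 3-OH.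
- Ring order: A ring from 2,4,6-trihydroxybenzaldehyde (4-O-benzylation, then lactonisation distinguishes O5 from O7); pyran ring by Wittig–lactonisation to a coumarin, then DIBAL-H/EtOH to the acetal; B ring from 2-(benzyloxy)phenol; no ring is formed after the coupling.

Key step: step 12

Remark: both enantiomers of the tartaric-acid-derived catalyst are available, so the sense of induction at C2 is taken as selectable and would be confirmed by correlation with the final product.

**Step 1**
Reactants: 1 3,4,5-tris(benzyloxy)benzoic acid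
Product: 2 3,4,5-tris(benzyloxy)benzoyl chloride
Conditions: (COCl)2, cat. DMF, CH2Cl2, 0 °C to rt
Reagents that add atoms: oxalyl chloride ClC(=O)C(=O)Cl
Why: DMF-catalysed conversion of a carboxylic acid into its acid chloride with oxalyl chloride is standard and leaves benzyl ethers untouched.

**Step 2**
Reactants: 3 2,4,6-trihydroxybenzaldehyde
Product: 4 4-(benzyloxy)-2,6-dihydroxybenzaldehyde
Conditions: BnBr (1.0 equiv), CsHCO3, MeCN, 60 °C
Reagents that add atoms: benzyl bromide BrCc1ccccc1
Why: The 4-OH is para to the formyl group and is the only hydroxyl not held in a hydrogen bond to C=O, so it is the most acidic and a mild-base Williamson etherification should alkylate it selectively, as known for 2,4-dihydroxybenzaldehydes.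

**Step 3**
Reactants: 4 4-(benzyloxy)-2,6-dihydroxybenzaldehyde
Product: 6 7-(benzyloxy)-5-hydroxy-2H-chromen-2-one, via cinnamate ester 5 (not isolated)
Conditions: Ph3P=CHCO2Et, PhNEt2, 200 °C
Reagents that add atoms: ethyl (triphenylphosphoranylidene)acetate CCOC(=O)C=P(c1ccccc1)(c1ccccc1)c1ccccc1
Why: Wittig olefination gives the o-hydroxycinnamate, which isomerises and lactonises at high temperature (classical coumarin synthesis); the two ortho hydroxyls of 4 are equivalent, so either closure gives the same coumarin and leaves the other as 5-OH, distinct from 7-OBn.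

**Step 4**
Reactants: 6 7-(benzyloxy)-5-hydroxy-2H-chromen-2-one
Product: 7 7-(benzyloxy)-5-(tert-butyldimethylsilyloxy)-2H-chromen-2-one
Conditions: TBSCl, imidazole, DMF, rt
Reagents that add atoms: tert-butyldimethylsilyl chloride CC(C)(C)[Si](C)(C)Cl
Why: Routine silylation of a phenol masks the 5-OH through the hydride step.

**Step 5**
Reactants: 7 7-(benzyloxy)-5-(tert-butyldimethylsilyloxy)-2H-chromen-2-one
Product: 9 rac-7-(benzyloxy)-5-(tert-butyldimethylsilyloxy)-2-ethoxy-2H-chromene, via lactol 8 (not isolated)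
Conditions: DIBAL-H (1.2 equiv), CH2Cl2, −78 °C; Rochelle salt work-up; then EtOH, cat. PPTS, rt
Reagents that add atoms: ethanol CCO
Why: DIBAL-H at −78 °C should stop at the tetrahedral aluminate of the lactone (partial reduction of a coumarin to its lactol), and acid-catalysed exchange with ethanol through the chromenylium ion gives the mixed acetal; C2 is racemic, which does not matter because step 12 is enantioconvergent.

**Step 6**
Reactants: 9 rac-7-(benzyloxy)-5-(tert-butyldimethylsilyloxy)-2-ethoxy-2H-chromene; 2 3,4,5-tris(benzyloxy)benzoyl chloride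
Product: 11 rac-7-(benzyloxy)-2-ethoxy-2H-chromen-5-yl 3,4,5-tris(benzyloxy)benzoate, via phenol 10 (not isolated)
Conditions: TBAF (1.05 equiv), THF, −40 °C; then Et3N, 2, −40 to 0 °C
Reagents that add atoms: none
Why: Fluoride cleaves the aryl silyl ether to the tetrabutylammonium phenoxide, which is O-acylated at once by the acid chloride under basic conditions that the acid-labile acetal should tolerate (one-flask desilylation–acylation).

**Step 7**
Reactants: 12 2-(benzyloxy)phenol
Product: 13 2-(benzyloxy)-4-bromophenol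
Conditions: NBS, MeCN, 0 °C
Reagents that add atoms: N-bromosuccinimide O=C1CCC(=O)N1Br
Why: Electrophilic aromatic bromination should go para to the free hydroxyl, the stronger donor, as with guaiacol.

**Step 8**
Reactants: 13 2-(benzyloxy)-4-bromophenol; 2 3,4,5-tris(benzyloxy)benzoyl chloride
Product: 14 2-(benzyloxy)-4-bromophenyl 3,4,5-tris(benzyloxy)benzoate
Conditions: Et3N, cat. DMAP, CH2Cl2, 0 °C to rt
Reagents that add atoms: none
Why: DMAP-catalysed acylation of a phenol with an acid chloride fixes the gallate on the oxygen para to bromine.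

**Step 9**
Reactants: 14 2-(benzyloxy)-4-bromophenyl 3,4,5-tris(benzyloxy)benzoate
Product: 15 2-(benzyloxy)-4-(4,4,5,5-tetramethyl-1,3,2-dioxaborolan-2-yl)phenyl 3,4,5-tris(benzyloxy)benzoate
Conditions: B2pin2, cat. Pd(dppf)Cl2, KOAc, 1,4-dioxane, 85 °C
Reagents that add atoms: bis(pinacolato)diboron CC1(C)OB(OC1(C)C)B1OC(C)(C)C(C)(C)O1
Why: Miyaura borylation of an aryl bromide with KOAc as base leaves aryl esters and benzyl ethers intact.

**Step 10**
Reactants: 15 pinacol boronate
Product: 16 {3-(benzyloxy)-4-[3,4,5-tris(benzyloxy)benzoyloxy]phenyl}boronic acid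
Conditions: NaIO4, NH4OAc, acetone/H2O, rt
Reagents that add atoms: water O
Why: Periodate cleaves the released pinacol and so drives hydrolysis of the boronate to the boronic acid under near-neutral conditions that spare the phenolic ester.

**Step 11**
Reactants: 16 boronic acid
Product: 17 diethyl {3-(benzyloxy)-4-[3,4,5-tris(benzyloxy)benzoyloxy]phenyl}boronate
Conditions: EtOH, 3 Å MS, CH2Cl2, rt; concentrated and used crude
Reagents that add atoms: ethanol CCO
Why: Esterification of a boronic acid with ethanol, driven by removal of water, gives the exchange-labile diethyl boronate needed for ligand exchange with the chiral diol.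

**Step 12**
Reactants: 11 rac-7-(benzyloxy)-2-ethoxy-2H-chromen-5-yl 3,4,5-tris(benzyloxy)benzoate; 17 diethyl arylboronate
Product: 19 (2S)-7-(benzyloxy)-2-{3-(benzyloxy)-4-[3,4,5-tris(benzyloxy)benzoyloxy]phenyl}-2H-chromen-5-yl 3,4,5-tris(benzyloxy)benzoate, via chromenylium ion 18 (not isolated)
Conditions: N,N-dibenzyltartaramic acid (10 mol%, the enantiomer that gives the 2S product), Yb(OTf)3 (8 mol%), EtOAc, −20 °C; chromatography on Et3N-deactivated silica
Reagents that add atoms: none
Why: The chiral tartaric-acid-derived diol exchanges onto boron of 17 and, helped by the lanthanide triflate, the resulting Lewis-acidic dioxaborolane takes the ethoxide from either enantiomer of racemic 11, giving the same achiral, 10π-aromatic chromenylium ion 18 paired with a chiral aryl borate, from which the aryl group migrates to C2 inside the ion pair. The closest known reaction type is the chiral diol/Lewis acid-catalysed enantioselective addition of aryl and alkenyl boronates to 2-alkoxy-2H-chromenes, a boron-to-carbon transfer related to the Petasis reaction. No ring is closed; the pyran ring passes intact through the cation. The one new stereocentre, C2, is set by the chiral diol on boron (catalyst control), which shields one face of the planar cation, so the step is enantioconvergent. It needs attack at C2 instead of C4 and on one face: delivery from the borate that has just received the ethoxide at C2, together with the peri 5-acyloxy group beside C4, should secure the first, and the choice of ligand enantiomer the second. The 4'-O-acyl group lowers the nucleophilicity of the aryl group, which the 7-benzyloxy-stabilised, longer-lived cation should tolerate, and it keeps O4' from ever becoming a free phenoxide that could open the pyran ring and erode C2.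

**Step 13**
Reactants: 19 (2S)-flav-3-ene
Product: 21 (2R,3S)-7-(benzyloxy)-2-{3-(benzyloxy)-4-[3,4,5-tris(benzyloxy)benzoyloxy]phenyl}-3-hydroxychroman-5-yl 3,4,5-tris(benzyloxy)benzoate, via C3 borane 20 (not isolated)
Conditions: BH3·SMe2, THF, 0 °C to rt; H2O; then Me3NO·2H2O, THF, rt to 45 °C
Reagents that add atoms: trimethylamine N-oxide C[N+](C)(C)[O-]
Why: Brown hydroboration adds B–H syn to the C3=C4 face opposite the C2 aryl group with boron at C3 (away from the aryl-bearing C4 and its peri 5-acyloxy group, next to the carbon bearing O1), and oxidation with retention gives the 2,3-trans alcohol as known for flav-3-enes, so C3 is set by substrate control from C2; the neutral amine N-oxide oxidant should spare the phenolic esters.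

**Step 14**
Reactants: 21 octabenzyl (2R,3S)-flavan-3-ol digallate
Product: 22 catechin 5,4'-di-O-gallate
Conditions: H2 (1 atm), Pd(OH)2/C, THF/EtOAc, rt
Reagents that add atoms: none
Why: Pd-catalysed hydrogenolysis removes all eight benzyl ethers in a neutral, alcohol-free medium in which the phenolic gallates should neither migrate nor cleave and the benzylic C2–O1 bond of the chroman should survive, as in standard catechin gallate end games.

**Compound list**
1 | 3,4,5-tris(benzyloxy)benzoic acid | OC(=O)c1cc(OCc2ccccc2)c(OCc2ccccc2)c(OCc2ccccc2)c1 | starting material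
2 | 3,4,5-tris(benzyloxy)benzoyl chloride | ClC(=O)c1cc(OCc2ccccc2)c(OCc2ccccc2)c(OCc2ccccc2)c1 | intermediate
3 | 2,4,6-trihydroxybenzaldehyde | O=Cc1c(O)cc(O)cc1O | starting material
4 | 4-(benzyloxy)-2,6-dihydroxybenzaldehyde | O=Cc1c(O)cc(OCc2ccccc2)cc1O | intermediate
5 | ethyl (E)-3-[4-(benzyloxy)-2,6-dihydroxyphenyl]prop-2-enoate | CCOC(=O)/C=C/c1c(O)cc(OCc2ccccc2)cc1O | intermediate
6 | 7-(benzyloxy)-5-hydroxy-2H-chromen-2-one | O=c1ccc2c(O)cc(OCc3ccccc3)cc2o1 | intermediate
7 | 7-(benzyloxy)-5-(tert-butyldimethylsilyloxy)-2H-chromen-2-one | O=c1ccc2c(O[Si](C)(C)C(C)(C)C)cc(OCc3ccccc3)cc2o1 | intermediate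
8 | rac-7-(benzyloxy)-5-(tert-butyldimethylsilyloxy)-2H-chromen-2-ol | OC1C=Cc2c(O[Si](C)(C)C(C)(C)C)cc(OCc3ccccc3)cc2O1 | intermediate
9 | rac-7-(benzyloxy)-5-(tert-butyldimethylsilyloxy)-2-ethoxy-2H-chromene | CCOC1C=Cc2c(O[Si](C)(C)C(C)(C)C)cc(OCc3ccccc3)cc2O1 | intermediate
10 | rac-7-(benzyloxy)-2-ethoxy-2H-chromen-5-ol (present as its tetrabutylammonium phenoxide) | CCOC1C=Cc2c(O)cc(OCc3ccccc3)cc2O1 | intermediate
11 | rac-7-(benzyloxy)-2-ethoxy-2H-chromen-5-yl 3,4,5-tris(benzyloxy)benzoate | CCOC1C=Cc2c(OC(=O)c3cc(OCc4ccccc4)c(OCc4ccccc4)c(OCc4ccccc4)c3)cc(OCc3ccccc3)cc2O1 | intermediate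
12 | 2-(benzyloxy)phenol | Oc1ccccc1OCc1ccccc1 | starting material
13 | 2-(benzyloxy)-4-bromophenol | Oc1ccc(Br)cc1OCc1ccccc1 | intermediate
14 | 2-(benzyloxy)-4-bromophenyl 3,4,5-tris(benzyloxy)benzoate | O=C(Oc1ccc(Br)cc1OCc1ccccc1)c1cc(OCc2ccccc2)c(OCc2ccccc2)c(OCc2ccccc2)c1 | intermediate
15 | 2-(benzyloxy)-4-(4,4,5,5-tetramethyl-1,3,2-dioxaborolan-2-yl)phenyl 3,4,5-tris(benzyloxy)benzoate | O=C(Oc1ccc(B2OC(C)(C)C(C)(C)O2)cc1OCc1ccccc1)c1cc(OCc2ccccc2)c(OCc2ccccc2)c(OCc2ccccc2)c1 | intermediate
16 | {3-(benzyloxy)-4-[3,4,5-tris(benzyloxy)benzoyloxy]phenyl}boronic acid | O=C(Oc1ccc(B(O)O)cc1OCc1ccccc1)c1cc(OCc2ccccc2)c(OCc2ccccc2)c(OCc2ccccc2)c1 | intermediate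
17 | diethyl {3-(benzyloxy)-4-[3,4,5-tris(benzyloxy)benzoyloxy]phenyl}boronate | CCOB(OCC)c1ccc(OC(=O)c2cc(OCc3ccccc3)c(OCc3ccccc3)c(OCc3ccccc3)c2)c(OCc2ccccc2)c1 | intermediate
18 | 7-(benzyloxy)-5-[3,4,5-tris(benzyloxy)benzoyloxy]chromenylium (1-benzopyrylium) ion | O=C(Oc1cc(OCc2ccccc2)cc2[o+]cccc12)c1cc(OCc2ccccc2)c(OCc2ccccc2)c(OCc2ccccc2)c1 | intermediate
19 | (2S)-7-(benzyloxy)-2-{3-(benzyloxy)-4-[3,4,5-tris(benzyloxy)benzoyloxy]phenyl}-2H-chromen-5-yl 3,4,5-tris(benzyloxy)benzoate | O=C(Oc1ccc([C@H]2Oc3cc(OCc4ccccc4)cc(OC(=O)c4cc(OCc5ccccc5)c(OCc5ccccc5)c(OCc5ccccc5)c4)c3C=C2)cc1OCc1ccccc1)c1cc(OCc2ccccc2)c(OCc2ccccc2)c(OCc2ccccc2)c1 | intermediate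
20 | C3 borane of 19: 3-boranyl chroman with boron trans to the C2 aryl group, otherwise substituted as 21 | O=C(Oc1ccc([C@H]2Oc3cc(OCc4ccccc4)cc(OC(=O)c4cc(OCc5ccccc5)c(OCc5ccccc5)c(OCc5ccccc5)c4)c3C[C@@H]2B)cc1OCc1ccccc1)c1cc(OCc2ccccc2)c(OCc2ccccc2)c(OCc2ccccc2)c1 | intermediate
21 | (2R,3S)-7-(benzyloxy)-2-{3-(benzyloxy)-4-[3,4,5-tris(benzyloxy)benzoyloxy]phenyl}-3-hydroxychroman-5-yl 3,4,5-tris(benzyloxy)benzoate | O=C(Oc1ccc([C@H]2Oc3cc(OCc4ccccc4)cc(OC(=O)c4cc(OCc5ccccc5)c(OCc5ccccc5)c(OCc5ccccc5)c4)c3C[C@@H]2O)cc1OCc1ccccc1)c1cc(OCc2ccccc2)c(OCc2ccccc2)c(OCc2ccccc2)c1 | intermediate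
22 | catechin 5,4'-di-O-gallate, (2R,3S) | O=C(Oc1ccc([C@H]2Oc3cc(O)cc(OC(=O)c4cc(O)c(O)c(O)c4)c3C[C@@H]2O)cc1O)c1cc(O)c(O)c(O)c1 | target

**Step count**
Total: 14 steps. Longest linear sequence: 8 steps (steps 2–6 then 12–14; the B-ring arm, steps 7–11 then 12–14, is equally long).

**Steps most likely to fail**

Step 12. The acyloxy-substituted aryl group may transfer from boron too slowly, so that the chromenylium ion is consumed by oligomerisation or re-addition of ethanol, or the facial selectivity may be low. The fallback uses a donor-substituted boronate inside the usual scope of this arylation and installs the B-ring gallate afterwards. It sets out from 13. Silylation (TBSCl, imidazole, DMF) should give tert-butyl[2-(benzyloxy)-4-bromophenoxy]dimethylsilane F1. Bromine–lithium exchange (n-BuLi, THF, −78 °C), B(OiPr)3 and a brief dilute HCl work-up should give [3-(benzyloxy)-4-(tert-butyldimethylsilyloxy)phenyl]boronic acid F2. EtOH with 3 Å MS should give diethyl [3-(benzyloxy)-4-(tert-butyldimethylsilyloxy)phenyl]boronate F3. Addition of F3 to acetal 11 under the step 12 catalyst should give (2S)-7-(benzyloxy)-2-[3-(benzyloxy)-4-(tert-butyldimethylsilyloxy)phenyl]-2H-chromen-5-yl 3,4,5-tris(benzyloxy)benzoate F4. TBAF is then added at −78 °C to F4 premixed with acid chloride 2 and Et3N, so that the 4'-phenoxide is acylated as it forms and cannot open the pyran ring through a quinone methide. This returns to the route at 19.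

Step 6. The phenoxide may expel ethoxide from the acetal (vinylogous elimination to a quinoid chromenone), or traces of acid from wet TBAF and the acid chloride may ionise the acetal, before acylation is complete. The fallback moves the A-ring acylation to after the C–C bond formation. It sets out from 9, which is used directly in the step 12 reaction with boronate 17 to give (2S)-2-(benzyloxy)-4-[7-(benzyloxy)-5-(tert-butyldimethylsilyloxy)-2H-chromen-2-yl]phenyl 3,4,5-tris(benzyloxy)benzoate F5. Pyridine-buffered HF·pyridine (THF, 0 °C) should then free (2S)-2-(benzyloxy)-4-[7-(benzyloxy)-5-hydroxy-2H-chromen-2-yl]phenyl 3,4,5-tris(benzyloxy)benzoate F6, which has no acetal left to ionise. Acylation with 2 (Et3N, cat. DMAP, CH2Cl2) returns to the route at 19.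

Step 13. Boron may be delivered partly to C4, or the phenolic esters may be reduced or cleaved during hydroboration and oxidative work-up. The fallback replaces hydroboration by epoxidation and reductive opening. It sets out from 19. Dimethyldioxirane (acetone/CH2Cl2, −20 °C) should epoxidise the C3=C4 bond anti to the C2 aryl group to give the 2,3-trans 3,4-epoxyflavan F7. Hydrogenolysis under the step 14 conditions should cleave the benzylic C4–O bond of the epoxide together with the eight benzyl ethers (Pd-catalysed hydrogenolysis of aryl epoxides at the benzylic carbon), which comes back to the route at 22.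

**Further compounds**
F1 | step 12 | tert-butyl[2-(benzyloxy)-4-bromophenoxy]dimethylsilane | CC(C)(C)[Si](C)(C)Oc1ccc(Br)cc1OCc1ccccc1
F2 | step 12 | [3-(benzyloxy)-4-(tert-butyldimethylsilyloxy)phenyl]boronic acid | CC(C)(C)[Si](C)(C)Oc1ccc(B(O)O)cc1OCc1ccccc1
F3 | step 12 | diethyl [3-(benzyloxy)-4-(tert-butyldimethylsilyloxy)phenyl]boronate | CCOB(OCC)c1ccc(O[Si](C)(C)C(C)(C)C)c(OCc2ccccc2)c1
F4 | step 12 | (2S)-7-(benzyloxy)-2-[3-(benzyloxy)-4-(tert-butyldimethylsilyloxy)phenyl]-2H-chromen-5-yl 3,4,5-tris(benzyloxy)benzoate | CC(C)(C)[Si](C)(C)Oc1ccc([C@H]2Oc3cc(OCc4ccccc4)cc(OC(=O)c4cc(OCc5ccccc5)c(OCc5ccccc5)c(OCc5ccccc5)c4)c3C=C2)cc1OCc1ccccc1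
F5 | step 6 | (2S)-2-(benzyloxy)-4-[7-(benzyloxy)-5-(tert-butyldimethylsilyloxy)-2H-chromen-2-yl]phenyl 3,4,5-tris(benzyloxy)benzoate | O=C(Oc1ccc([C@H]2Oc3cc(OCc4ccccc4)cc(O[Si](C)(C)C(C)(C)C)c3C=C2)cc1OCc1ccccc1)c1cc(OCc2ccccc2)c(OCc2ccccc2)c(OCc2ccccc2)c1
F6 | step 6 | (2S)-2-(benzyloxy)-4-[7-(benzyloxy)-5-hydroxy-2H-chromen-2-yl]phenyl 3,4,5-tris(benzyloxy)benzoate | O=C(Oc1ccc([C@H]2Oc3cc(OCc4ccccc4)cc(O)c3C=C2)cc1OCc1ccccc1)c1cc(OCc2ccccc2)c(OCc2ccccc2)c(OCc2ccccc2)c1
F7 | step 13 | 2,3-trans 3,4-epoxyflavan from 19 (epoxide oxygen anti to the C2 aryl group), otherwise substituted as 19 | O=C(Oc1ccc([C@H]2Oc3cc(OCc4ccccc4)cc(OC(=O)c4cc(OCc5ccccc5)c(OCc5ccccc5)c(OCc5ccccc5)c4)c3[C@@H]6O[C@H]26)cc1OCc1ccccc1)c1cc(OCc2ccccc2)c(OCc2ccccc2)c(OCc2ccccc2)c1
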